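The target is the malonate diester of two identical (5S,9S,10S)-labda-7,13E-dien-15-ol units, so one alcohol is made and esterified twice. Its ring B is built by forming C5–C6 on a ring-contracted precursor: in a hydrindenol whose five-membered ring (C5, C7, C8, C9, C10) holds a temporary C5=C7 double bond, a hydroxyl-directed Simmons–Smith methylenation adds the unsubstituted methylene C6 across C5=C7, closing the cyclopropane C5–C6–C7. Acid-triggered strain release then breaks C5–C7 and leaves C6 between C5 and C7 in the six-membered ring B. The step exploits that C6 is a bare CH2 between ring-fusion C5 and olefinic C7.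

Key step: step 7

Remark: labdane numbering is used throughout (ring A = C1–C5, C10; ring B = C5–C10; C17 = methyl on C8; C20 = methyl on C10). Centres that are erased later (C8 carbinol, cyclopropane C5/C7, and C9 before step 10) are left undefined in the SMILES.

Step 1
Reactants: 1 2,2,6-trimethylcyclohexanone; 2 allyl chloroformate
Product: 3 allyl 2,6,6-trimethylcyclohex-1-en-1-yl carbonate
Conditions: LiN(SiMe3)2, THF, 0 °C; then 2, −78 → 23 °C
Reagents that add atoms: allyl chloroformate (2), C=CCOC(Cl)=O
Why: The ketone has a single enolisable position (the future C10–H), and the hard chloroformate should acylate the hindered tetrasubstituted lithium enolate on oxygen (enol carbonate formation).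

Step 2
Reactants: 3 allyl 2,6,6-trimethylcyclohex-1-en-1-yl carbonate
Product: 4 (R)-2-allyl-2,6,6-trimethylcyclohexan-1-one
Conditions: Pd2(dba)3 (2.5 mol %), (R)-t-BuPHOX (6 mol %), THF, 23 °C
Reagents that add atoms: none
Why: Decarboxylative asymmetric allylic alkylation (Tsuji allylation): zerovalent palladium ionises the allyl carbonate, CO2 leaves, and the enolate recombines with the allyl fragment inside the chiral P,N-ligand pocket, which sets the quaternary C10; the (R)-ligand is chosen because this ligand family gives the ketone with the same descriptor as the ligand.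

Step 3
Reactants: 4 (R)-2-allyl-2,6,6-trimethylcyclohexan-1-one
Product: 5 (R)-2,2,6-trimethyl-6-(2-oxopropyl)cyclohexan-1-one
Conditions: PdCl2 (5 mol %), Cu(OAc)2·H2O (25 mol %), O2 (1 atm), DMA/H2O, 23 °C
Reagents that add atoms: water, O
Why: Tsuji–Wacker oxidation: Markovnikov hydroxypalladation of the terminal alkene places the ketone on the future C8 and leaves the future C7 as a methyl group.

Step 4
Reactants: 5 (R)-2,2,6-trimethyl-6-(2-oxopropyl)cyclohexan-1-one
Product: 6 (R)-4,4,7a-trimethyl-1,4,5,6,7,7a-hexahydro-2H-inden-2-one (enone C5=C7–C8=O)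
Conditions: KOH, xylenes, 110 °C (Dean–Stark)
Reagents that add atoms: none
Why: Intramolecular aldol condensation: the methyl ketone enolate (C7) attacks the hindered, non-enolisable C5 ketone in a five-membered closure, and irreversible dehydration pulls the equilibrium over, installing the temporary C5=C7 bond.

Step 5
Reactants: 6 bicyclic enone; 7 2-(2-bromoethyl)-2-methyl-1,3-dioxolane
Product: 8 C9-alkylated enone, (7aR)-4,4,7a-trimethyl-1-[2-(2-methyl-1,3-dioxolan-2-yl)ethyl]-1,4,5,6,7,7a-hexahydro-2H-inden-2-one (C9 epimers)
Conditions: LiN(i-Pr)2, THF, −78 °C; then 7, DMPU, −78 → 0 °C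
Reagents that add atoms: 2-(2-bromoethyl)-2-methyl-1,3-dioxolane (7), CC1(CCBr)OCCO1
Why: Kinetic enolate alkylation: C9 is the only acidic position (the γ-carbon C4 is quaternary), so the cross-conjugated lithium enolate is alkylated there by SN2; the C9 configuration is not controlled here and is corrected in step 10.

Step 6
Reactants: 8 C9-alkylated enone
Product: 9 allylic alcohol, the corresponding inden-2-ol (C8 and C9 epimers)
Conditions: i-Bu2AlH, CH2Cl2, −78 °C
Reagents that add atoms: none
Why: 1,2-Reduction of the cyclopentenone by the aluminium hydride gives the allylic alcohol that directs the next step; the new C8 centre is removed again in step 8.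

Step 7
Reactants: 9 allylic alcohol
Product: 10 cyclopropyl carbinol (cyclopropane C5–C6–C7 fused on the five-membered ring)
Conditions: Et2Zn (5 equiv), CH2I2 (10 equiv), CH2Cl2, 0 → 23 °C
Reagents that add atoms: diiodomethane, ICI
Why: The zinc alkoxide of the C8 hydroxyl holds an iodomethylzinc carbenoid and passes its CH2 (the future C6) to the C5=C7 double bond through a concerted butterfly transition state, so C5–C6 and C6–C7 form together. The closest known reaction type is the hydroxyl-directed Simmons–Smith cyclopropanation (Furukawa modification) of cyclic allylic alcohols, which tolerates fully substituted alkene carbons next to quaternary centres. The ring closed is the three-membered ring C5–C6–C7, by syn [2+1] addition. The new centres C5 and C7 are set cis to the C8 oxygen by the directing group; both are erased in steps 9 and 10, so either carbinol epimer can be used. The selectivity needed is reaction at a very congested trisubstituted alkene; it is secured by intramolecular delivery from the neighbouring alkoxide and by the absence of any other alkene in 9.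

Step 8
Reactants: 10 cyclopropyl carbinol
Product: 11 cyclopropyl ketone (C8 ketone conjugated to cyclopropane C5–C6–C7)
Conditions: Dess–Martin periodinane, NaHCO3, CH2Cl2, 23 °C
Reagents that add atoms: none
Why: Dess–Martin oxidation under buffered conditions turns the carbinol into the conjugated cyclopropyl ketone without ionising the acid-labile cyclopropylcarbinol or the dioxolane.

Step 9
Reactants: 11 cyclopropyl ketone
Product: 12 13,13-ethylenedioxy-14,15,17-trinorlabd-5-en-8-one (C9 epimers)
Conditions: anhydrous TsOH (0.3 equiv), toluene, 80 °C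
Reagents that add atoms: none
Why: Acid-catalysed homoconjugate opening of a cyclopropyl ketone: the protonated C8 carbonyl pulls open the cyclopropane bond to the carbon that best carries positive charge (tertiary C5, as in the isomerisation of sabina ketone to 4-isopropylcyclohexenone), so the temporary C5–C7 bond breaks, C6 becomes a ring member between C5 and C7, and loss of a C6 proton gives the C5=C6 alkene; without water the dioxolane should stay, and any conjugated C6=C7 isomer converges in step 10.

Step 10
Reactants: 12 13,13-ethylenedioxy-14,15,17-trinorlabd-5-en-8-one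
Product: 14 (5S,9R,10S)-13,13-ethylenedioxy-14,15,17-trinorlabdan-8-one, via C9-epimeric ketone 13 (not isolated)
Conditions: Mn(dpm)3 (10 mol %), PhSiH3, t-BuOOH, i-PrOH, 23 °C; then NaOMe, MeOH, 23 °C
Reagents that add atoms: none
Why: Metal-hydride hydrogen atom transfer hydrogenation (Mukaiyama-type): a hydrogen atom adds to C6 and the tertiary C5 radical takes the second hydrogen on the α face, away from the axial C19 and C20 methyl groups, which should give the trans ring fusion (5α-H); methoxide then equilibrates C9 next to the C8 ketone towards the equatorial side chain (9α-H).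

Step 11
Reactants: 14 trans-fused 8-ketone
Product: 15 13,13-ethylenedioxy-14,15,17-trinorlabd-7-en-8-yl trifluoromethanesulfonate
Conditions: KN(SiMe3)2, THF, −78 °C; then PhNTf2, −78 → 0 °C
Reagents that add atoms: N-phenylbis(trifluoromethanesulfonimide), O=S(=O)(N(c1ccccc1)S(=O)(=O)C(F)(F)F)C(F)(F)F
Why: Kinetic enolisation should take the C7 methylene and not the hindered C9 methine, and O-triflation fixes the C7=C8 double bond (enol triflate formation).

Step 12
Reactants: 15 enol triflate
Product: 16 13,13-ethylenedioxy-14,15-dinorlabd-7-ene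
Conditions: MeMgBr, Fe(acac)3 (5 mol %), THF/NMP, −30 → 0 °C
Reagents that add atoms: methylmagnesium bromide, C[Mg]Br
Why: Iron-catalysed Kumada-type cross-coupling of the alkenyl triflate with MeMgBr puts the C17 methyl on C8 without moving the double bond.

Step 13
Reactants: 16 13,13-ethylenedioxy-14,15-dinorlabd-7-ene
Product: 17 14,15-dinorlabd-7-en-13-one
Conditions: PPTS, acetone/H2O (10:1), 50 °C
Reagents that add atoms: water, O
Why: Acetal hydrolysis under weak acid frees the C13 ketone while the trisubstituted C7=C8 alkene should not be protonated.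

Step 14
Reactants: 17 14,15-dinorlabd-7-en-13-one
Product: 19 15,16-dinorlabd-7-en-13-yne, via enol phosphate 18 (not isolated)
Conditions: LiN(i-Pr)2 (1.1 equiv), THF, −78 °C; ClP(O)(OEt)2, −78 → 23 °C; then LiN(i-Pr)2 (2.2 equiv), −78 → 23 °C
Reagents that add atoms: diethyl chlorophosphate, CCOP(=O)(Cl)OCC (its atoms stay in 18 only and leave again)
Why: Kinetic deprotonation at the methyl group, O-phosphorylation and base-induced elimination of diethyl phosphate (Negishi alkyne synthesis from a methyl ketone) give the terminal alkyne.

Step 15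
Reactants: 19 15,16-dinorlabd-7-en-13-yne
Product: 20 (5S,9S,10S)-labda-7,13E-dien-15-ol
Conditions: AlMe3 (3 equiv), Cp2ZrCl2 (0.25 equiv), CH2Cl2, 23 °C; then n-BuLi, THF, −78 °C; (CH2O)n, −78 → 23 °C
Reagents that add atoms: trimethylaluminium, C[Al](C)C; paraformaldehyde (as formaldehyde), C=O
Why: Negishi zirconium-catalysed carboalumination: syn addition of methyl and aluminium across the alkyne puts aluminium on the terminal carbon, and hydroxymethylation of the alkenyl alanate with retention gives the (E)-trisubstituted allylic alcohol; the C7=C8 alkene should not react.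

Step 16
Reactants: 20 (5S,9S,10S)-labda-7,13E-dien-15-ol (2 equiv); 21 malonyl dichloride
Product: 22 bis[(5S,9S,10S)-labda-7,13E-dien-15-yl] malonate (CNP0113044.1)
Conditions: pyridine, CH2Cl2, −20 → 0 °C
Reagents that add atoms: malonyl dichloride (21), O=C(Cl)CC(Cl)=O
Why: Double O-acylation of the primary allylic alcohol by the diacid chloride (esterification in pyridine) joins two identical halves of one enantiomer to the C2-symmetric malonate.

Compound list
1 | 2,2,6-trimethylcyclohexanone | CC1CCCC(C)(C)C1=O | starting material
2 | allyl chloroformate | C=CCOC(Cl)=O | starting material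
3 | allyl 2,6,6-trimethylcyclohex-1-en-1-yl carbonate | CC1=C(OC(=O)OCC=C)C(C)(C)CCC1 | intermediate
4 | (R)-2-allyl-2,6,6-trimethylcyclohexan-1-one | C=CC[C@@]1(C)CCCC(C)(C)C1=O | intermediate
5 | (R)-2,2,6-trimethyl-6-(2-oxopropyl)cyclohexan-1-one | CC(=O)C[C@@]1(C)CCCC(C)(C)C1=O | intermediate
6 | (R)-4,4,7a-trimethyl-1,4,5,6,7,7a-hexahydro-2H-inden-2-one | CC1(C)CCC[C@]2(C)CC(=O)C=C12 | intermediate
7 | 2-(2-bromoethyl)-2-methyl-1,3-dioxolane | CC1(CCBr)OCCO1 | starting material
8 | C9-alkylated enone (C9 epimers) | CC1(C)CCC[C@]2(C)C(CCC3(C)OCCO3)C(=O)C=C12 | intermediate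
9 | allylic alcohol (C8 and C9 epimers) | CC1(C)CCC[C@]2(C)C(CCC3(C)OCCO3)C(O)C=C12 | intermediate
10 | cyclopropyl carbinol, cyclopropane C5–C6–C7 | CC1(C)CCC[C@]2(C)C(CCC3(C)OCCO3)C(O)C4CC124 | intermediate
11 | cyclopropyl ketone | CC1(C)CCC[C@]2(C)C(CCC3(C)OCCO3)C(=O)C4CC124 | intermediate
12 | 13,13-ethylenedioxy-14,15,17-trinorlabd-5-en-8-one (C9 epimers) | CC1(C)CCC[C@]2(C)C(CCC3(C)OCCO3)C(=O)CC=C12 | intermediate
13 | 13,13-ethylenedioxy-14,15,17-trinorlabdan-8-one, 5α-H, C9 epimer mixture | O=C1CC[C@H]2C(C)(C)CCC[C@]2(C)C1CCC3(C)OCCO3 | intermediate (not isolated)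
14 | (5S,9R,10S)-13,13-ethylenedioxy-14,15,17-trinorlabdan-8-one | O=C1CC[C@H]2C(C)(C)CCC[C@]2(C)[C@H]1CCC3(C)OCCO3 | intermediate
15 | 13,13-ethylenedioxy-14,15,17-trinorlabd-7-en-8-yl trifluoromethanesulfonate | O=S(=O)(OC1=CC[C@H]2C(C)(C)CCC[C@]2(C)[C@H]1CCC3(C)OCCO3)C(F)(F)F | intermediate
16 | 13,13-ethylenedioxy-14,15-dinorlabd-7-ene | CC1=CC[C@H]2C(C)(C)CCC[C@]2(C)[C@H]1CCC3(C)OCCO3 | intermediate
17 | 14,15-dinorlabd-7-en-13-one | CC1=CC[C@H]2C(C)(C)CCC[C@]2(C)[C@H]1CCC(C)=O | intermediate
18 | diethyl 14,15-dinorlabda-7,13(16)-dien-13-yl phosphate | CC1=CC[C@H]2C(C)(C)CCC[C@]2(C)[C@H]1CCC(=C)OP(=O)(OCC)OCC | intermediate (not isolated)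
19 | 15,16-dinorlabd-7-en-13-yne | CC1=CC[C@H]2C(C)(C)CCC[C@]2(C)[C@H]1CCC#C | intermediate
20 | (5S,9S,10S)-labda-7,13E-dien-15-ol | CC1=CC[C@H]2C(C)(C)CCC[C@]2(C)[C@H]1CC/C(C)=C/CO | intermediate
21 | malonyl dichloride | O=C(Cl)CC(Cl)=O | starting material
22 | bis[(5S,9S,10S)-labda-7,13E-dien-15-yl] malonate | CC1=CC[C@H]2C(C)(C)CCC[C@]2(C)[C@H]1CC/C(C)=C/COC(=O)CC(=O)OC/C=C(\C)CC[C@H]1C(C)=CC[C@H]2C(C)(C)CCC[C@]12C | target

Total step count: 16. Longest linear sequence: 16 steps (from 1 to 22).

Steps most likely to fail

Step 9. The tertiary cation at C5 sits between two quaternary carbons, so a 1,2-methyl shift from C4 may compete with loss of the C6 proton, and the acid may also strip the dioxolane. The fallback changes from the cationic to the radical manifold. It sets out from 11: slow addition of Bu3SnH with AIBN in benzene at 80 °C should form the O-stannyl ketyl at C8, whose reversible cyclopropylcarbinyl opening can drain through the tertiary C5 radical. Hydrogen transfer to the α face of that radical would give the tributylstannyl enol ether F1. Treatment with NaOMe in MeOH, as in the second half of step 10, releases and equilibrates the ketone, so the route is rejoined at 14 and compound 12 is bypassed.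

Step 5. Substitution at the α′-carbon next to the quaternary C10 may be slow, so that elimination of HBr from the bromide or O-alkylation takes over. The fallback sets out from 6: LiN(i-Pr)2 and Me3SiCl give the 2-silyloxy diene F2. Mukaiyama–Michael addition of F2 to methyl vinyl ketone (TiCl4, CH2Cl2, −78 °C) gives the enedione F3. Selective ketalisation of its unhindered methyl ketone (ethylene glycol, PPTS, benzene, Dean–Stark) rejoins the route at 8.

Step 7. The zinc carbenoid may fail to reach the congested C5=C7 bond, above all in the carbinol epimer whose oxygen lies on the face of the two axial methyl groups. The fallback replaces the directed carbenoid by a small free carbene and sets out from 9: silylation (t-BuMe2SiCl, imidazole, DMF) gives the silyl ether F4. Dibromocarbene addition (CHBr3, KOt-Bu, pentane, 0 °C) gives the gem-dibromocyclopropane F5. Radical debromination (Bu3SnH, AIBN, benzene, 80 °C) gives the cyclopropane F6, and Bu4NF in THF removes the silyl group, rejoining the route at 10.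

Further compounds
F1 | step 9 | tributylstannyl enol ether of 13 (C7=C8–OSnBu3, 5α-H) | CCCC[Sn](CCCC)(CCCC)OC1=CC[C@H]2C(C)(C)CCC[C@]2(C)C1CCC3(C)OCCO3
F2 | step 5 | 2-(trimethylsilyloxy) diene of 6 | CC1(C)CCC[C@]2(C)C=C(O[Si](C)(C)C)C=C12
F3 | step 5 | C9-(3-oxobutyl) enedione | CC1(C)CCC[C@]2(C)C(CCC(C)=O)C(=O)C=C12
F4 | step 7 | tert-butyldimethylsilyl ether of 9 | CC1(C)CCC[C@]2(C)C(CCC3(C)OCCO3)C(O[Si](C)(C)C(C)(C)C)C=C12
F5 | step 7 | gem-dibromocyclopropane silyl ether | CC1(C)CCC[C@]2(C)C(CCC3(C)OCCO3)C(O[Si](C)(C)C(C)(C)C)C4C(Br)(Br)C124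
F6 | step 7 | tert-butyldimethylsilyl ether of 10 | CC1(C)CCC[C@]2(C)C(CCC3(C)OCCO3)C(O[Si](C)(C)C(C)(C)C)C4CC124
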